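## Analysis of the target

Target 36 is built from two trans-2,3-diaryl-2,3-dihydrobenzofurans joined through one shared arene. Ring A (C3a to C7a) carries a hydroxyl at C4 and the (E)-4-hydroxystyryl group at C6 and is fused to dihydrofuran ring B (O1, C2, C3). C2 is bound to C7' of the central arene, ring C, which has a hydroxyl at C4' and is fused to dihydrofuran ring D (O1', C2', C3'); C3 and C3' each bear a 3,5-dihydroxyphenyl group and C2' a 2,4-dihydroxyphenyl group. The four stereocentres C2, C3, C2' and C3' are all R, so the two aryl groups are trans on each dihydrofuran. Sensitive groups are the nine phenols, the stilbene double bond and the benzylic ether bonds C2–O1 and C2'–O1', which ionise readily under acid. The main difficulty is that C3 and C3' are diarylmethine centres with no neighbouring activating group, so they cannot be equilibrated, and they are too far apart to control one another; each must be set in absolute terms. The strategy rests on one feature: C2 is attached to C7' of ring C, with O1' (on C7a') ortho and the C4' oxygen para to that position, so a cation at C2 is strongly stabilised. Read backwards, ring B is what remains of a 3,4-diaryl-3,4-dihydrocoumarin once its carbonyl carbon has been excised, and ring D, whose C2' carries a 2,4-dioxygenated aryl group, can be read the same way.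

## Retrosynthetic reasoning

**36 to 33 and 34.** All nine phenols are carried as methyl ethers, so 36 comes from the permethyl ether 35 by Lewis-acid demethylation. The stilbene is cut at the C6–vinyl bond, giving core bromide 33 and 4-methoxystyrene 34. This keeps the acid- and radical-sensitive alkene out of all earlier steps. The forward Heck reaction must give the E-alkene at an aryl bromide that lies meta to both ring A oxygens.

**33 to 32 (O1–C2).** Ring B is opened at O1–C2 and not at C3–C3a, because C2 is the one carbon of ring B that supports a cation. Placing a carboxyl group on C2 leads to the N-acyloxyphthalimide 32, in which the ring A oxygen is masked as a silyl ether. The forward step must expel the carboxyl carbon, convert C2 into a cation by radical–polar crossover and let the silyl ether oxygen close the ring trans to the C3 aryl group. C3 is not touched.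

**32 to 28.** Ester 32 comes from silyl ether acid 31 and N-hydroxyphthalimide 14. Acid 31 is the ring-opened, O-silylated form of dihydrocoumarin 28. In the lactone, the carbon that becomes C3 of the target is a configurationally stable diarylmethine with no acidic hydrogen. The opening has to be run so that the free hydroxy acid never appears, since it would close again.

**28 to 21 and 25.** The lactone is cut at C3–C4 and at the acyl–oxygen bond, a formal [4+2] disconnection. It gives the ring C/D arylacetic acid 21 and ortho-quinone methide 27, which is released from sulfone 25. This is the convergent union of the two halves. A chiral isothiourea acting on the activated acid must fix the diarylmethine carbon (the later C3) as R against a remote, already defined ring D.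

**25 to 23, 4 and 22.** Sulfone 25 is cut at the benzylic carbon–aryl bond, to salicylaldehyde 23 and Grignard reagent 4, which is prepared from bromide 3. Aldehyde 23 is the monodemethylation product of the symmetric dimethoxy aldehyde 22, so no regiochemical question arises.

**21 to 18.** The acetic acid side chain on C7' is cut at the aryl–CH2 bond, leading through malonate 19 to ring D bromide 18. The side chain is installed only after ring D exists. An arylacetic acid placed ortho to the free ring C phenol would lactonise, and it would offer a second enolisable position in the first cycloaddition. The bromine therefore holds this position from the start.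

**18 to 10.** Ring D is opened at O1'–C2' by the same decarboxylative logic, but in its stepwise, documented form. Ester 15 gives methyl ether 16 by intermolecular capture of the cation by the alcohol cosolvent, and desilylation and acid then close the ring. The road to 32 therefore contains no untested reaction, and the sequence rehearses the key step. Ester 15 comes from acid 13 and that from lactone 10.

**10 to 7, 6, 4, 2 and 1.** Lactone 10 is cut like 28, into the commercial arylacetic acid 7 and the ortho-quinone methide 9 from sulfone 6. Sulfone 6 comes from aldehyde 2 and the same Grignard reagent 4; one batch of 4, made from bromide 3, serves both sulfones. Aldehyde 2 comes from phenol 1 by formylation at its only free ortho position.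

## Alternatives that were turned down

**Alternative 1:** Ring D would be made from a flavanone, with the bond C3'–C3a' formed by an aryl shift. Chromanone A2 is treated with PhI(OAc)2 and H2SO4 in trimethyl orthoformate. Its enol ether is attacked by trivalent iodine at flavanone C3, and aryl carbon C4a then shifts from C4 to C3 while the iodine departs in reduced form. The pyranone contracts to the trans ester A1, and the former C4 ends up outside the ring as the ester carbon.
- For: the oxidative ring contraction is documented on flavanones and gives the trans ring; A2 is two steps from simple aromatics; the bromine of A1 is the handle for the side chain.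
- Against: A1 has a carboxyl carbon where the target has an aryl group, so C3' must be rebuilt by a decarboxylative arylation.
- Against: the only stereocentre of A2 lies β to a ketone with a phenoxide leaving group and racemises through the chalcone.
- Against: the iodine reagent can attack the 2,4-dimethoxyphenyl ring, and ring B is left unsolved.
- Comparison: as a ring contraction it is better precedented than the closure chosen here. The chosen route offers instead both aryl groups in place before the contraction, the non-equilibrating centres set by a catalyst in a stable lactone, and one logic for both dihydrofurans.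

**Alternative 2:** Ring A would be built, not bought. Pyrone A4 is a 4-methoxy-6-styryl-2-pyrone whose C3 carries the C3–C2 chain, with an ethynyl ether on the C2 oxygen. A thermal intramolecular Diels–Alder addition of the alkyne to pyrone carbons C3 and C6 forms bonds C3a–C7a and C6–C7, and the bicyclic adduct then extrudes CO2. This gives the permethylated target A3 (identical with 35), with ring A aromatised and ring B closed at once.
- For: two rings and two C–C bonds in one thermal step, regiochemistry fixed by the tether, no late cross-coupling. In bond economy and convergence it is clearly stronger than the chosen key step, which forms one C–O bond.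
- Against: A4 is a terminal ynol ether of a 2,4-dialkoxybenzylic secondary alcohol. Such ethers ionise or rearrange to ketenes well below the temperature an electron-rich 4-alkoxypyrone needs to react with an electron-rich alkyne.
- Against: C2 must be set as an open-chain carbinol anti to C3 before the ring exists and cannot be corrected later; no reliable method sets C3 next to the pyrone.
- Comparison: the chosen route gives up the one-step aromatisation. In return its precursor 32 is assembled from stable intermediates, and C2 is formed under substrate control from a planar cation.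

**Alternative 3:** Ring A would enter as a cyclohexane-1,3-dione. Mn(OAc)3 converts dione A7 into the radical at its C2, which attacks stilbene A6 at the alkene carbon that carries the 3,5-dimethoxyphenyl group and so forms C3–C3a. The resulting benzylic radical next to ring C gives up an electron to a second equivalent of trivalent manganese, and the enol oxygen then forms O1–C2 to give the hexahydrobenzofuranone A5. A5 must then be aromatised, O-methylated and homologated from ester to styryl.
- For: a well-known oxidative annulation that forms two bonds and ring B in one step, with the right regiochemistry and trans geometry, from a stilbene that is easily reached from 18. On bonds formed per step it beats the chosen closure.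
- Against: nothing sets the absolute configuration of C3. The two faces of the alkene of A6 differ only through the distant ring D, so the 2R,3R and 2S,3S rings are expected as a mixture.
- Against: stoichiometric Mn(OAc)3 in hot acetic acid and the later dehydrogenation are hard on the acid-labile ring D, and at least four further steps are needed to reach the stage of 33.
- Comparison: the chosen strategy is longer before its key step, but sets C3 by catalyst control and ends directly in the aromatic bromide 33.

Key step: step 16

Assumption: (2S,3R)-HyperBTM is taken to give the 4R lactones on the usual enolate model; if lactone 10 proves to be 4S, the enantiomeric catalyst is used in steps 4 and 13.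

Remark: C3 of lactones 10 and 28 (C2 of the acids and esters made from them) is drawn with the configuration of the trans lactone; this centre later becomes a radical and its configuration has no bearing on the route.

## Route

Step 1
Reactants: 1 2-bromo-5-methoxyphenol
Product: 2 3-bromo-2-hydroxy-6-methoxybenzaldehyde
Conditions: MgCl2, Et3N, (CH2O)n, MeCN, reflux
Reagents that add atoms: paraformaldehyde (formaldehyde), C=O
Why: Magnesium-phenoxide-directed ortho-formylation (Casnati–Skattebøl); the only free ortho position of 1 lies between OH and OMe, so the regiochemistry cannot vary.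

Step 2
Reactants: 3 1-bromo-3,5-dimethoxybenzene
Product: 4 3,5-dimethoxyphenylmagnesium bromide (titrated THF solution, kept under argon)
Conditions: Mg turnings, I2 (cat.), THF, reflux; titrate
Reagents that add atoms: magnesium, [Mg]
Why: Grignard reagent formation by insertion of magnesium metal into the aryl–bromine bond, a simple addition without co-product; one batch is prepared and drawn on for steps 3 and 12.

Step 3
Reactants: 4 3,5-dimethoxyphenylmagnesium bromide; 2 3-bromo-2-hydroxy-6-methoxybenzaldehyde
Product: 6 6-bromo-2-[(3,5-dimethoxyphenyl)(4-methylphenylsulfonyl)methyl]-3-methoxyphenol (racemic sulfone), via benzhydrol 5 (not isolated)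
Conditions: 4 (2.5 equiv), THF, add 2, 0 °C to rt; then p-TolSO2Na, 2 M HCl, CH2Cl2, rt
Reagents that add atoms: sodium p-toluenesulfinate, Cc1ccc(cc1)S(=O)[O-].[Na+]
Why: Grignard 1,2-addition to the salicylaldehyde (one equivalent is spent on the phenol), then acid-induced ionisation of the doubly activated benzhydrol and S-alkylation of sulfinate. The crude benzhydrol is not purified because it is acid-labile, and the stereocentre of the sulfone is erased when the quinone methide is released.

Step 4
Reactants: 7 (2,4-dimethoxyphenyl)acetic acid; 6 ring C sulfone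
Product: 10 (3R,4R)-8-bromo-3-(2,4-dimethoxyphenyl)-4-(3,5-dimethoxyphenyl)-5-methoxy-3,4-dihydro-2H-chromen-2-one (trans lactone), via mixed pivalic anhydride 8 (not isolated), via ortho-quinone methide 9 (not isolated)
Conditions: 7, t-BuCOCl, i-Pr2NEt, CH2Cl2, 0 °C; then 6, (2S,3R)-HyperBTM (10 mol %), Cs2CO3, rt
Reagents that add atoms: none
Why: Isothiourea-catalysed Michael addition–lactonisation (formal [4+2]) of a C(1)-ammonium enolate with an ortho-quinone methide released from the sulfone by base. The enolate is held planar by its O···S contact and shielded on one face by the phenyl group of the catalyst, so the methide carbon is approached from the open face and C4 (the later C3') is set R under catalyst control; C3 forms in the same bond formation and is lost later.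

Step 5
Reactants: 10 ring D lactone
Product: 13 (2R,3R)-3-[3-bromo-2-(tert-butyldimethylsilyloxy)-6-methoxyphenyl]-2-(2,4-dimethoxyphenyl)-3-(3,5-dimethoxyphenyl)propanoic acid, via dilithium salt 11 (not isolated), via bis-silyl compound 12 (not isolated)
Conditions: LiOH, THF/H2O, rt; evaporate; TBSCl, imidazole, DMF, rt; then AcOH, THF/H2O, rt
Reagents that add atoms: lithium hydroxide, [Li+].[OH-]; tert-butyldimethylsilyl chloride, CC(C)(C)[Si](C)(C)Cl
Why: Saponification opens the lactone irreversibly to the phenoxide carboxylate, which is silylated on both oxygens without ever being acidified (the free hydroxy acid would relactonise). The silyl ester, far more labile than the hindered aryl silyl ether, is then hydrolysed selectively by aqueous acetic acid.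

Step 6
Reactants: 13 silyl ether acid; 14 N-hydroxyphthalimide
Product: 15 1,3-dioxoisoindolin-2-yl (2R,3R)-3-[3-bromo-2-(tert-butyldimethylsilyloxy)-6-methoxyphenyl]-2-(2,4-dimethoxyphenyl)-3-(3,5-dimethoxyphenyl)propanoate
Conditions: DIC, DMAP (10 mol %), CH2Cl2, 0 °C to rt
Reagents that add atoms: none
Why: Carbodiimide (Steglich-type) esterification to the redox-active ester; the silyl ether keeps the phenol from attacking the active ester and re-forming the lactone.

Step 7
Reactants: 15 redox-active ester
Product: 16 tert-butyl{6-bromo-2-[(1R)-1-(3,5-dimethoxyphenyl)-2-(2,4-dimethoxyphenyl)-2-methoxyethyl]-3-methoxyphenoxy}dimethylsilane (both epimers at the methoxy-bearing carbon)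
Conditions: fac-Ir(ppy)3 (1 mol %), MeOH/CH2Cl2 1:4, blue LEDs (450 nm), rt
Reagents that add atoms: methanol, CO
Why: Photoredox radical–polar crossover decarboxylative etherification: the excited iridium complex reduces the ester, which loses CO2 and phthalimide anion, and the 2,4-dimethoxybenzylic radical is oxidised by tetravalent iridium to a cation that methanol captures. The diarylmethine centre is untouched; the two epimers at the new ether carbon, and any material already cyclised through the silyl ether, converge in step 8.

Step 8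
Reactants: 16 benzylic methyl ether
Product: 18 (2R,3R)-7-bromo-2-(2,4-dimethoxyphenyl)-3-(3,5-dimethoxyphenyl)-4-methoxy-2,3-dihydro-1-benzofuran, via phenol 17 (not isolated)
Conditions: TBAF, THF, 0 °C; then TFA, CH2Cl2, 0 °C
Reagents that add atoms: none
Why: Fluoride frees the phenol, acid ionises the 2,4-dimethoxybenzylic methyl ether, and the phenol closes ring D in a 5-exo-trig cyclisation (acid-mediated cyclisation of benzylic ethers onto phenols). C2' forms trans to the C3' aryl group because the oxygen adds to the cation face anti to it, and because the C2'–O1' bond can ionise again under the acid, which funnels material to the more stable trans ring.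

Step 9
Reactants: 18 ring D bromide
Product: 19 diethyl 2-[(2R,3R)-2-(2,4-dimethoxyphenyl)-3-(3,5-dimethoxyphenyl)-4-methoxy-2,3-dihydro-1-benzofuran-7-yl]propanedioate
Conditions: diethyl malonate, Pd(OAc)2 (2 mol %), P(t-Bu)3·HBF4 (4 mol %), K3PO4, toluene, 80 °C
Reagents that add atoms: diethyl malonate, CCOC(=O)CC(=O)OCC
Why: Palladium-catalysed arylation of a malonate enolate; the bulky electron-rich phosphine allows oxidative addition of the ortho-alkoxy aryl bromide to zerovalent palladium, and the basic medium leaves the acid-sensitive ring D alone.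

Step 10
Reactants: 19 arylmalonate
Product: 21 2-[(2R,3R)-2-(2,4-dimethoxyphenyl)-3-(3,5-dimethoxyphenyl)-4-methoxy-2,3-dihydro-1-benzofuran-7-yl]acetic acid, via disodium arylmalonate 20 (not isolated)
Conditions: NaOH, EtOH/H2O, 60 °C; then AcOH, 70 °C
Reagents that add atoms: sodium hydroxide, [Na+].[OH-]
Why: Saponification followed by decarboxylation of the arylmalonic acid, which loses CO2 readily on warming at mildly acidic pH; mineral acid is avoided because of ring D.

Step 11
Reactants: 22 4-bromo-2,6-dimethoxybenzaldehyde
Product: 23 4-bromo-2-hydroxy-6-methoxybenzaldehyde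
Conditions: BCl3, CH2Cl2, −78 to 0 °C
Reagents that add atoms: none
Why: Chelation-controlled monodemethylation ortho to the formyl group; the boron chelate formed after the first cleavage deactivates the second methoxy group, and the two methoxy groups are equivalent.

Step 12
Reactants: 4 3,5-dimethoxyphenylmagnesium bromide; 23 4-bromo-2-hydroxy-6-methoxybenzaldehyde
Product: 25 5-bromo-2-[(3,5-dimethoxyphenyl)(4-methylphenylsulfonyl)methyl]-3-methoxyphenol (racemic sulfone), via benzhydrol 24 (not isolated)
Conditions: 4 (2.5 equiv), THF, add 23, 0 °C to rt; then p-TolSO2Na, 2 M HCl, CH2Cl2, rt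
Reagents that add atoms: sodium p-toluenesulfinate, Cc1ccc(cc1)S(=O)[O-].[Na+]
Why: Same Grignard addition and acid-mediated sulfinate alkylation as in step 3; the aryl bromide of ring A is inert to the aryl Grignard reagent at this temperature.

Step 13
Reactants: 21 ring C/D arylacetic acid; 25 ring A sulfone
Product: 28 (3R,4R)-7-bromo-3-[(2R,3R)-2-(2,4-dimethoxyphenyl)-3-(3,5-dimethoxyphenyl)-4-methoxy-2,3-dihydro-1-benzofuran-7-yl]-4-(3,5-dimethoxyphenyl)-5-methoxy-3,4-dihydro-2H-chromen-2-one (trans lactone), via mixed pivalic anhydride 26 (not isolated), via ortho-quinone methide 27 (not isolated)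
Conditions: 21, t-BuCOCl, i-Pr2NEt, CH2Cl2, 0 °C; then 25, (2S,3R)-HyperBTM (20 mol %), Cs2CO3, rt
Reagents that add atoms: none
Why: Same isothiourea-catalysed Michael addition–lactonisation as in step 4, here as the convergent union. The catalyst-bound enolate of 21 adds to the methide carbon of 27 from its open face and sets C4 (C3 of ring B) as R; because ring D is already a single enantiomer, any C4 epimer is a diastereomer and can be removed by chromatography.

Step 14
Reactants: 28 ring B lactone
Product: 31 (2R,3R)-3-[4-bromo-2-(tert-butyldimethylsilyloxy)-6-methoxyphenyl]-2-[(2R,3R)-2-(2,4-dimethoxyphenyl)-3-(3,5-dimethoxyphenyl)-4-methoxy-2,3-dihydro-1-benzofuran-7-yl]-3-(3,5-dimethoxyphenyl)propanoic acid, via dilithium salt 29 (not isolated), via bis-silyl compound 30 (not isolated)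
Conditions: LiOH, THF/H2O, rt; evaporate; TBSCl, imidazole, DMF, rt; then AcOH, THF/H2O, rt
Reagents that add atoms: lithium hydroxide, [Li+].[OH-]; tert-butyldimethylsilyl chloride, CC(C)(C)[Si](C)(C)Cl
Why: As in step 5: irreversible saponification, silylation of both oxygens of the salt and selective hydrolysis of the silyl ester; ring D is stable to these basic and weakly acidic conditions.

Step 15
Reactants: 31 silyl ether acid; 14 N-hydroxyphthalimide
Product: 32 1,3-dioxoisoindolin-2-yl (2R,3R)-3-[4-bromo-2-(tert-butyldimethylsilyloxy)-6-methoxyphenyl]-2-[(2R,3R)-2-(2,4-dimethoxyphenyl)-3-(3,5-dimethoxyphenyl)-4-methoxy-2,3-dihydro-1-benzofuran-7-yl]-3-(3,5-dimethoxyphenyl)propanoate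
Conditions: DIC, DMAP (10 mol %), CH2Cl2, 0 °C to rt
Reagents that add atoms: none
Why: Carbodiimide (Steglich-type) esterification as in step 6; the silyl ether prevents relactonisation of the active ester.

Step 16
Reactants: 32 N-acyloxyphthalimide
Product: 33 (2R,3R)-6-bromo-2-[(2R,3R)-2-(2,4-dimethoxyphenyl)-3-(3,5-dimethoxyphenyl)-4-methoxy-2,3-dihydro-1-benzofuran-7-yl]-3-(3,5-dimethoxyphenyl)-4-methoxy-2,3-dihydro-1-benzofuran
Conditions: fac-Ir(ppy)3 (2 mol %), CH2Cl2 (degassed), blue LEDs (450 nm), rt
Reagents that add atoms: none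
Why: Proposed new method: photoexcited fac-Ir(ppy)3 passes one electron to the N-acyloxyphthalimide, whose radical anion breaks down into CO2, phthalimide anion and a secondary benzylic radical at C2; tetravalent iridium then oxidises this radical, which has O1' ortho and the C4' methoxy group para on ring C, to a cation best described as a para-quinone methide oxonium ion, and the catalyst returns to trivalent iridium. The oxygen of the ring A silyl ether adds to C2 in a 5-exo-trig closure (ring B, bond O1–C2) and phthalimide anion removes the silyl group from the silyloxonium ion. The closest known reaction types are the photoredox radical–polar crossover decarboxylative etherification of N-acyloxyphthalimides with alcohols (used in step 7) and the cyclisation of silyl ethers onto cations with loss of the silyl group; their combination as an intramolecular capture by an aryl silyl ether is new. C2 is the only new stereocentre and is under substrate control: the oxygen adds to the face of the planar cation anti to the 3,5-dimethoxyphenyl group on C3, giving the trans ring, and since the neutral medium does not re-ionise the product this is a kinetic result (a trace of acid would equilibrate any cis isomer through C2–O1 ionisation). C3 is part of neither the radical nor the cation and keeps its configuration. The step needs capture by oxygen to outrun loss of the C3 proton, which would give a triarylethylene and erase C3; the short tether, the long lifetime of the doubly oxygen-stabilised cation and the absence of any base stronger than phthalimide anion should secure this, and CH2Cl2 is used because it cannot intercept the cation. Closure through the other ortho oxygen of ring A, the methoxy group, should be slower because an oxonium ion gives up a methyl group far less readily than a silyl group, and it would give the same ring skeleton with the silyl ether left at C4, which the final step would cleave as well; the aryl bromides are not reduced by the photocatalyst.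

Step 17
Reactants: 33 core bromide; 34 4-methoxystyrene
Product: 35 (2R,3R)-2-[(2R,3R)-2-(2,4-dimethoxyphenyl)-3-(3,5-dimethoxyphenyl)-4-methoxy-2,3-dihydro-1-benzofuran-7-yl]-3-(3,5-dimethoxyphenyl)-4-methoxy-6-[(E)-2-(4-methoxyphenyl)ethenyl]-2,3-dihydro-1-benzofuran
Conditions: Pd(OAc)2 (5 mol %), P(o-tolyl)3 (10 mol %), Et3N, DMF, 110 °C
Reagents that add atoms: none
Why: Heck reaction; the bromide lies meta to both ring A oxygens and is not deactivated, and the neutral pathway with a bromide and a monodentate phosphine gives β-arylation of the styrene and the E-alkene by syn β-hydride elimination.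

Step 18
Reactants: 35 permethyl ether
Product: 36 (2R,3R)-2-[(2R,3R)-2-(2,4-dihydroxyphenyl)-3-(3,5-dihydroxyphenyl)-4-hydroxy-2,3-dihydro-1-benzofuran-7-yl]-3-(3,5-dihydroxyphenyl)-6-[(E)-2-(4-hydroxyphenyl)ethenyl]-2,3-dihydro-1-benzofuran-4-ol (target)
Conditions: BBr3 (excess), CH2Cl2, −78 °C to rt
Reagents that add atoms: none
Why: Lewis-acid cleavage of the nine aryl methyl ethers; reversible ionisation at C2–O1 or C2'–O1' can only return the trans rings, and C3 and C3' carry no acidic hydrogen.

## Compound list

1 | 2-bromo-5-methoxyphenol | COc1ccc(Br)c(O)c1 | starting material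
2 | 3-bromo-2-hydroxy-6-methoxybenzaldehyde | COc1ccc(Br)c(O)c1C=O | intermediate
3 | 1-bromo-3,5-dimethoxybenzene | COc1cc(Br)cc(OC)c1 | starting material
4 | 3,5-dimethoxyphenylmagnesium bromide (titrated THF solution) | COc1cc(OC)cc([Mg]Br)c1 | intermediate
5 | (3-bromo-2-hydroxy-6-methoxyphenyl)(3,5-dimethoxyphenyl)methanol, racemic (formed in the flask) | COc1cc(OC)cc(c1)C(O)c1c(O)c(Br)ccc1OC | intermediate
6 | 6-bromo-2-[(3,5-dimethoxyphenyl)(4-methylphenylsulfonyl)methyl]-3-methoxyphenol, racemic | Cc1ccc(cc1)S(=O)(=O)C(c1cc(OC)cc(OC)c1)c1c(O)c(Br)ccc1OC | intermediate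
7 | (2,4-dimethoxyphenyl)acetic acid | COc1ccc(CC(O)=O)c(OC)c1 | starting material
8 | (2,4-dimethoxyphenyl)acetic pivalic anhydride (formed in the flask) | COc1ccc(CC(=O)OC(=O)C(C)(C)C)c(OC)c1 | intermediate
9 | 2-bromo-6-(3,5-dimethoxybenzylidene)-5-methoxycyclohexa-2,4-dien-1-one, ortho-quinone methide of ring C (formed in the flask) | COc1cc(OC)cc(C=C2C(=O)C(Br)=CC=C2OC)c1 | intermediate
10 | (3R,4R)-8-bromo-3-(2,4-dimethoxyphenyl)-4-(3,5-dimethoxyphenyl)-5-methoxy-3,4-dihydro-2H-chromen-2-one | O=C1Oc2c(Br)ccc(OC)c2[C@@H](c2cc(OC)cc(OC)c2)[C@@H]1c1ccc(OC)cc1OC | intermediate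
11 | dilithium (2R,3R)-3-(3-bromo-6-methoxy-2-oxidophenyl)-2-(2,4-dimethoxyphenyl)-3-(3,5-dimethoxyphenyl)propanoate (formed in the flask) | [Li+].[Li+].[O-]C(=O)[C@@H](c1ccc(OC)cc1OC)[C@@H](c1c([O-])c(Br)ccc1OC)c1cc(OC)cc(OC)c1 | intermediate
12 | tert-butyldimethylsilyl (2R,3R)-3-[3-bromo-2-(tert-butyldimethylsilyloxy)-6-methoxyphenyl]-2-(2,4-dimethoxyphenyl)-3-(3,5-dimethoxyphenyl)propanoate (formed in the flask) | CC(C)(C)[Si](C)(C)OC(=O)[C@@H](c1ccc(OC)cc1OC)[C@@H](c1c(O[Si](C)(C)C(C)(C)C)c(Br)ccc1OC)c1cc(OC)cc(OC)c1 | intermediate
13 | (2R,3R)-3-[3-bromo-2-(tert-butyldimethylsilyloxy)-6-methoxyphenyl]-2-(2,4-dimethoxyphenyl)-3-(3,5-dimethoxyphenyl)propanoic acid | OC(=O)[C@@H](c1ccc(OC)cc1OC)[C@@H](c1c(O[Si](C)(C)C(C)(C)C)c(Br)ccc1OC)c1cc(OC)cc(OC)c1 | intermediate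
14 | N-hydroxyphthalimide | O=C1c2ccccc2C(=O)N1O | starting material
15 | 1,3-dioxoisoindolin-2-yl (2R,3R)-3-[3-bromo-2-(tert-butyldimethylsilyloxy)-6-methoxyphenyl]-2-(2,4-dimethoxyphenyl)-3-(3,5-dimethoxyphenyl)propanoate | O=C(ON1C(=O)c2ccccc2C1=O)[C@@H](c1ccc(OC)cc1OC)[C@@H](c1c(O[Si](C)(C)C(C)(C)C)c(Br)ccc1OC)c1cc(OC)cc(OC)c1 | intermediate
16 | tert-butyl{6-bromo-2-[(1R)-1-(3,5-dimethoxyphenyl)-2-(2,4-dimethoxyphenyl)-2-methoxyethyl]-3-methoxyphenoxy}dimethylsilane, both epimers at the methoxy-bearing carbon | COC(c1ccc(OC)cc1OC)[C@@H](c1c(O[Si](C)(C)C(C)(C)C)c(Br)ccc1OC)c1cc(OC)cc(OC)c1 | intermediate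
17 | 6-bromo-2-[(1R)-1-(3,5-dimethoxyphenyl)-2-(2,4-dimethoxyphenyl)-2-methoxyethyl]-3-methoxyphenol (formed in the flask) | COC(c1ccc(OC)cc1OC)[C@@H](c1c(O)c(Br)ccc1OC)c1cc(OC)cc(OC)c1 | intermediate
18 | (2R,3R)-7-bromo-2-(2,4-dimethoxyphenyl)-3-(3,5-dimethoxyphenyl)-4-methoxy-2,3-dihydro-1-benzofuran | Brc1ccc(OC)c2c1O[C@@H](c1ccc(OC)cc1OC)[C@@H]2c1cc(OC)cc(OC)c1 | intermediate
19 | diethyl 2-[(2R,3R)-2-(2,4-dimethoxyphenyl)-3-(3,5-dimethoxyphenyl)-4-methoxy-2,3-dihydro-1-benzofuran-7-yl]propanedioate | CCOC(=O)C(C(=O)OCC)c1ccc(OC)c2c1O[C@@H](c1ccc(OC)cc1OC)[C@@H]2c1cc(OC)cc(OC)c1 | intermediate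
20 | disodium 2-[(2R,3R)-2-(2,4-dimethoxyphenyl)-3-(3,5-dimethoxyphenyl)-4-methoxy-2,3-dihydro-1-benzofuran-7-yl]propanedioate (formed in the flask) | [Na+].[Na+].[O-]C(=O)C(C([O-])=O)c1ccc(OC)c2c1O[C@@H](c1ccc(OC)cc1OC)[C@@H]2c1cc(OC)cc(OC)c1 | intermediate
21 | 2-[(2R,3R)-2-(2,4-dimethoxyphenyl)-3-(3,5-dimethoxyphenyl)-4-methoxy-2,3-dihydro-1-benzofuran-7-yl]acetic acid | OC(=O)Cc1ccc(OC)c2c1O[C@@H](c1ccc(OC)cc1OC)[C@@H]2c1cc(OC)cc(OC)c1 | intermediate
22 | 4-bromo-2,6-dimethoxybenzaldehyde | COc1cc(Br)cc(OC)c1C=O | starting material
23 | 4-bromo-2-hydroxy-6-methoxybenzaldehyde | COc1cc(Br)cc(O)c1C=O | intermediate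
24 | (4-bromo-2-hydroxy-6-methoxyphenyl)(3,5-dimethoxyphenyl)methanol, racemic (formed in the flask) | COc1cc(OC)cc(c1)C(O)c1c(O)cc(Br)cc1OC | intermediate
25 | 5-bromo-2-[(3,5-dimethoxyphenyl)(4-methylphenylsulfonyl)methyl]-3-methoxyphenol, racemic | Cc1ccc(cc1)S(=O)(=O)C(c1cc(OC)cc(OC)c1)c1c(O)cc(Br)cc1OC | intermediate
26 | mixed pivalic anhydride of acid 21 (formed in the flask) | CC(C)(C)C(=O)OC(=O)Cc1ccc(OC)c2c1O[C@@H](c1ccc(OC)cc1OC)[C@@H]2c1cc(OC)cc(OC)c1 | intermediate
27 | 3-bromo-6-(3,5-dimethoxybenzylidene)-5-methoxycyclohexa-2,4-dien-1-one, ortho-quinone methide of ring A (formed in the flask) | COc1cc(OC)cc(C=C2C(=O)C=C(Br)C=C2OC)c1 | intermediate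
28 | (3R,4R)-7-bromo-3-[(2R,3R)-2-(2,4-dimethoxyphenyl)-3-(3,5-dimethoxyphenyl)-4-methoxy-2,3-dihydro-1-benzofuran-7-yl]-4-(3,5-dimethoxyphenyl)-5-methoxy-3,4-dihydro-2H-chromen-2-one | O=C1Oc2cc(Br)cc(OC)c2[C@@H](c2cc(OC)cc(OC)c2)[C@@H]1c1ccc(OC)c2c1O[C@@H](c1ccc(OC)cc1OC)[C@@H]2c1cc(OC)cc(OC)c1 | intermediate
29 | dilithium salt of the ring-opened hydroxy acid of 28 (formed in the flask) | [Li+].[Li+].[O-]C(=O)[C@@H](c1ccc(OC)c2c1O[C@@H](c1ccc(OC)cc1OC)[C@@H]2c1cc(OC)cc(OC)c1)[C@@H](c1c([O-])cc(Br)cc1OC)c1cc(OC)cc(OC)c1 | intermediate
30 | tert-butyldimethylsilyl ester of acid 31 (formed in the flask) | CC(C)(C)[Si](C)(C)OC(=O)[C@@H](c1ccc(OC)c2c1O[C@@H](c1ccc(OC)cc1OC)[C@@H]2c1cc(OC)cc(OC)c1)[C@@H](c1c(O[Si](C)(C)C(C)(C)C)cc(Br)cc1OC)c1cc(OC)cc(OC)c1 | intermediate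
31 | (2R,3R)-3-[4-bromo-2-(tert-butyldimethylsilyloxy)-6-methoxyphenyl]-2-[(2R,3R)-2-(2,4-dimethoxyphenyl)-3-(3,5-dimethoxyphenyl)-4-methoxy-2,3-dihydro-1-benzofuran-7-yl]-3-(3,5-dimethoxyphenyl)propanoic acid | OC(=O)[C@@H](c1ccc(OC)c2c1O[C@@H](c1ccc(OC)cc1OC)[C@@H]2c1cc(OC)cc(OC)c1)[C@@H](c1c(O[Si](C)(C)C(C)(C)C)cc(Br)cc1OC)c1cc(OC)cc(OC)c1 | intermediate
32 | 1,3-dioxoisoindolin-2-yl ester of acid 31 (precursor of the key step) | O=C(ON1C(=O)c2ccccc2C1=O)[C@@H](c1ccc(OC)c2c1O[C@@H](c1ccc(OC)cc1OC)[C@@H]2c1cc(OC)cc(OC)c1)[C@@H](c1c(O[Si](C)(C)C(C)(C)C)cc(Br)cc1OC)c1cc(OC)cc(OC)c1 | intermediate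
33 | (2R,3R)-6-bromo-2-[(2R,3R)-2-(2,4-dimethoxyphenyl)-3-(3,5-dimethoxyphenyl)-4-methoxy-2,3-dihydro-1-benzofuran-7-yl]-3-(3,5-dimethoxyphenyl)-4-methoxy-2,3-dihydro-1-benzofuran | Brc1cc(OC)c2c(c1)O[C@@H](c1ccc(OC)c3c1O[C@@H](c1ccc(OC)cc1OC)[C@@H]3c1cc(OC)cc(OC)c1)[C@@H]2c1cc(OC)cc(OC)c1 | intermediate
34 | 4-methoxystyrene | C=Cc1ccc(OC)cc1 | starting material
35 | nona-O-methyl ether of the target | COc1ccc(/C=C/c2cc(OC)c3c(c2)O[C@@H](c2ccc(OC)c4c2O[C@@H](c2ccc(OC)cc2OC)[C@@H]4c2cc(OC)cc(OC)c2)[C@@H]3c2cc(OC)cc(OC)c2)cc1 | intermediate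
36 | CNP0217875.2, (2R,3R)-2-[(2R,3R)-2-(2,4-dihydroxyphenyl)-3-(3,5-dihydroxyphenyl)-4-hydroxy-2,3-dihydro-1-benzofuran-7-yl]-3-(3,5-dihydroxyphenyl)-6-[(E)-2-(4-hydroxyphenyl)ethenyl]-2,3-dihydro-1-benzofuran-4-ol | Oc1ccc(/C=C/c2cc(O)c3c(c2)O[C@@H](c2ccc(O)c4c2O[C@@H](c2ccc(O)cc2O)[C@@H]4c2cc(O)cc(O)c2)[C@@H]3c2cc(O)cc(O)c2)cc1 | target

## Step count and least certain steps

Total: 18 steps. Longest linear sequence: 15 steps (steps 1, 3 to 10 and 13 to 18). Step 2 (Grignard reagent 4, used in steps 3 and 12) and steps 11 and 12 (sulfone 25) are side branches.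

**Step 16 (key step).** The most likely failure is that the hindered, weakly nucleophilic aryl silyl ether oxygen attacks too slowly, so that the cation loses the C3 proton (elimination that also erases C3) or the radical is reduced before crossover. The fallback uses known chemistry only and runs from 32 to 33. Ester 32 is irradiated with fac-Ir(ppy)3 in MeOH/CH2Cl2, exactly as in step 7, so that the cation is captured by methanol to give methyl ether F1. Treatment with TBAF gives phenol F2, and TFA then ionises the benzylic ether and closes ring B to 33, as in step 8.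

**Step 13.** The risk is poor facial selectivity at the methide carbon. The catalyst and the chiral acid 21 may be mismatched; quinone methide 27 carries a methoxy group next to the methide carbon and may react in a twisted geometry; and a carbonate-mediated background addition may compete. The same concern applies in milder form to step 4. The fallback runs from 21 to 28 and changes the mode of activation. Acid 21 is coupled with 3,5-dimethylpyrazole (DIC) to give the N-acylpyrazole F3. A cinchona-derived squaramide then catalyses its Michael addition to 27, released from 25 with aqueous Na2CO3 in CHCl3, and lactonisation with loss of the pyrazole gives 28. Here the catalyst binds the quinone methide oxygen by hydrogen bonds and selects the methide face directly.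

**Step 18.** The risk is acid-promoted side reactions during the long exposure to BBr3 and HBr: protonation of the stilbene followed by Friedel–Crafts cyclisation onto a resorcinol ring, and incomplete cleavage of nine ethers. The fallback changes the order of events and runs from 33 to 36. Bromide 33, which has no alkene, is demethylated with BBr3 to octaphenol F4 and acetylated (Ac2O, pyridine) to octaacetate F5. A Heck reaction with commercial 4-acetoxystyrene under the conditions of step 17 gives nonaacetate F6, and K2CO3 in MeOH releases 36.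

**Step 7.** The risk is loss of the C3' proton from the cation, or hydrogen-atom transfer to the radical in the protic medium, in place of capture by methanol. The fallback runs from 13 to 16 and skips ester 15. Acid 13 is electrolysed at constant current at a graphite anode in MeOH with 2,4,6-collidine (Hofer–Moest decarboxylative methoxylation), which gives 16 directly with methanol as bulk solvent.

## Further compounds

F1 | step 16 | tert-butyl{5-bromo-2-[(1R)-2-[(2R,3R)-2-(2,4-dimethoxyphenyl)-3-(3,5-dimethoxyphenyl)-4-methoxy-2,3-dihydro-1-benzofuran-7-yl]-1-(3,5-dimethoxyphenyl)-2-methoxyethyl]-3-methoxyphenoxy}dimethylsilane, both epimers at the methoxy-bearing carbon | COC(c1ccc(OC)c2c1O[C@@H](c1ccc(OC)cc1OC)[C@@H]2c1cc(OC)cc(OC)c1)[C@@H](c1c(O[Si](C)(C)C(C)(C)C)cc(Br)cc1OC)c1cc(OC)cc(OC)c1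
F2 | step 16 | 5-bromo-2-[(1R)-2-[(2R,3R)-2-(2,4-dimethoxyphenyl)-3-(3,5-dimethoxyphenyl)-4-methoxy-2,3-dihydro-1-benzofuran-7-yl]-1-(3,5-dimethoxyphenyl)-2-methoxyethyl]-3-methoxyphenol | COC(c1ccc(OC)c2c1O[C@@H](c1ccc(OC)cc1OC)[C@@H]2c1cc(OC)cc(OC)c1)[C@@H](c1c(O)cc(Br)cc1OC)c1cc(OC)cc(OC)c1
F3 | step 13 | 2-[(2R,3R)-2-(2,4-dimethoxyphenyl)-3-(3,5-dimethoxyphenyl)-4-methoxy-2,3-dihydro-1-benzofuran-7-yl]-1-(3,5-dimethyl-1H-pyrazol-1-yl)ethan-1-one | Cc1cc(C)n(n1)C(=O)Cc1ccc(OC)c2c1O[C@@H](c1ccc(OC)cc1OC)[C@@H]2c1cc(OC)cc(OC)c1
F4 | step 18 | (2R,3R)-6-bromo-2-[(2R,3R)-2-(2,4-dihydroxyphenyl)-3-(3,5-dihydroxyphenyl)-4-hydroxy-2,3-dihydro-1-benzofuran-7-yl]-3-(3,5-dihydroxyphenyl)-2,3-dihydro-1-benzofuran-4-ol | Brc1cc(O)c2c(c1)O[C@@H](c1ccc(O)c3c1O[C@@H](c1ccc(O)cc1O)[C@@H]3c1cc(O)cc(O)c1)[C@@H]2c1cc(O)cc(O)c1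
F5 | step 18 | octaacetate of F4 | Brc1cc(OC(C)=O)c2c(c1)O[C@@H](c1ccc(OC(C)=O)c3c1O[C@@H](c1ccc(OC(C)=O)cc1OC(C)=O)[C@@H]3c1cc(OC(C)=O)cc(OC(C)=O)c1)[C@@H]2c1cc(OC(C)=O)cc(OC(C)=O)c1
F6 | step 18 | nonaacetate of the target | CC(=O)Oc1ccc(/C=C/c2cc(OC(C)=O)c3c(c2)O[C@@H](c2ccc(OC(C)=O)c4c2O[C@@H](c2ccc(OC(C)=O)cc2OC(C)=O)[C@@H]4c2cc(OC(C)=O)cc(OC(C)=O)c2)[C@@H]3c2cc(OC(C)=O)cc(OC(C)=O)c2)cc1
F0 | step 7 | none | none
A1 | alternative 1 | methyl (2R,3R)-7-bromo-2-(2,4-dimethoxyphenyl)-4-methoxy-2,3-dihydro-1-benzofuran-3-carboxylate (trans) | Brc1ccc(OC)c2c1O[C@@H](c1ccc(OC)cc1OC)[C@@H]2C(=O)OC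
A2 | alternative 1 | (2R)-8-bromo-2-(2,4-dimethoxyphenyl)-5-methoxy-2,3-dihydro-4H-chromen-4-one | O=C1C[C@H](c2ccc(OC)cc2OC)Oc2c(Br)ccc(OC)c12
A3 | alternative 2 | nona-O-methyl ether of the target (identical with 35) | COc1ccc(/C=C/c2cc(OC)c3c(c2)O[C@@H](c2ccc(OC)c4c2O[C@@H](c2ccc(OC)cc2OC)[C@@H]4c2cc(OC)cc(OC)c2)[C@@H]3c2cc(OC)cc(OC)c2)cc1
A4 | alternative 2 | 3-[(1R,2R)-2-[(2R,3R)-2-(2,4-dimethoxyphenyl)-3-(3,5-dimethoxyphenyl)-4-methoxy-2,3-dihydro-1-benzofuran-7-yl]-1-(3,5-dimethoxyphenyl)-2-(ethynyloxy)ethyl]-4-methoxy-6-[(E)-2-(4-methoxyphenyl)ethenyl]-2H-pyran-2-one | COc1ccc(/C=C/C2=CC(OC)=C([C@@H](c3cc(OC)cc(OC)c3)[C@@H](OC#C)c3ccc(OC)c4c3O[C@@H](c3ccc(OC)cc3OC)[C@@H]4c3cc(OC)cc(OC)c3)C(=O)O2)cc1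
A5 | alternative 3 | methyl (2R,3R)-2-[(2R,3R)-2-(2,4-dimethoxyphenyl)-3-(3,5-dimethoxyphenyl)-4-methoxy-2,3-dihydro-1-benzofuran-7-yl]-3-(3,5-dimethoxyphenyl)-4-oxo-2,3,4,5,6,7-hexahydro-1-benzofuran-6-carboxylate (C6 epimers) | COC(=O)C1CC(=O)C2=C(C1)O[C@@H](c1ccc(OC)c3c1O[C@@H](c1ccc(OC)cc1OC)[C@@H]3c1cc(OC)cc(OC)c1)[C@@H]2c1cc(OC)cc(OC)c1
A6 | alternative 3 | (2R,3R)-2-(2,4-dimethoxyphenyl)-3-(3,5-dimethoxyphenyl)-7-[(E)-2-(3,5-dimethoxyphenyl)ethenyl]-4-methoxy-2,3-dihydro-1-benzofuran | COc1cc(/C=C/c2ccc(OC)c3c2O[C@@H](c2ccc(OC)cc2OC)[C@@H]3c2cc(OC)cc(OC)c2)cc(OC)c1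
A7 | alternative 3 | methyl 3,5-dioxocyclohexane-1-carboxylate | COC(=O)C1CC(=O)CC(=O)C1
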